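Compound numbers refer to the compound list after the steps. Ring atoms of the target lactone are numbered O1, C2 (carbonyl), C3, C4, C5; the six-membered intermediates 11 and 12 use pyran numbering (O1, C2, C3, C4, C5, C6).

## Analysis of the target

Target 17 is a γ-butyrolactone with an exocyclic methylene on C3 conjugated to the C2 carbonyl, a free carboxyl on C4, and a 13-acetoxytridecyl chain on C5. Its only stereocentres are C4 (S) and C5 (R); they are adjacent and their substituents are trans. The α-methylene lactone is the most fragile element: it adds amines, thiols, phosphines and hydride, and base can move the double bond into the ring. The primary acetate excludes hydroxide, alkoxide, hydride and organometallic reagents once it is in place, and C4–H (α to the acid, allylic) makes strong base a threat to the trans relationship. The synthesis is hard because three carboxyl-level carbons (C2, the C4 carboxyl, the acetate) must stay distinguishable, the C4/C5 pair needs absolute control, and the methylene has to arrive last under nearly neutral conditions. The strategy rests on C3: a lactone carrying a carboxyl on C3 in place of the methylene is what a one-carbon ring contraction of a six-membered β-keto lactone delivers. O1, C2, C3, C4, C5 and the carbon of that carboxyl are therefore read as the six ring atoms of a 6-alkyl-pyran-2,4-dione that bears the future C4 carboxyl as an ester. The extruded carbonyl carbon becomes the activating group for a decarboxylative methylenation, and the six-membered ring is an aldol–lactonisation product of a symmetrical 3-oxoglutarate and a C14 aldehyde, in which only C5 needs reagent control.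

## Retrosynthetic reasoning

**17 to diacid 15 (through Mannich base 16).** The C3=CH2 bond is cut first, because the acrylate unit tolerates neither nucleophiles, hydrogenation nor base and must be made last. The cut leaves a carboxyl on C3: in 15 it makes C3 acidic enough to be aminomethylated by an iminium ion in a buffered medium, and it is then lost by decarboxylation together with the amine. One carbon comes in and one goes out with no base stronger than a secondary amine. The forward reaction has to place the double bond exocyclic and leave the acetate and both stereocentres alone.

**15 to benzyl ester 14.** The two carboxyls of 15 are distinguished in the precursor: the one on C4 is a benzyl ester, the one on C3 is free. Hydrogenolysis is chosen because 14 contains nothing else that such conditions reduce, and it must precede the methylenation for the same reason.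

**14 to diazo lactone 12 (through ketene 13).** This is the strategic disconnection. The C3–C4 bond of 14 is cut and C4 is reattached to the carbon of the C3 carboxyl. The ring grows from five to six members and becomes the 3-diazo-pyran-2,4-dione 12, whose C3, C4 (ketone), C5 and C6 are C3, the carboxyl carbon, C4 and C5 of 14. The cut is made here and not at C4–C5 or O1–C5 because those bonds define the stereocentres, which are easier to control in a six-membered β-keto lactone: C6 of 12 is fixed beforehand, and C5, flanked by ketone and ester, equilibrates to trans. What is gained is a precursor made by simple lactonisation and a C3 carboxyl that costs no extra step. The forward reaction has to expel the diazo nitrogen, shift C5 (not the ring oxygen) from the ketone carbon to C3 with retention, and hydrate ketene 13.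

**12 to β-keto lactone 11.** The C=N2 bond is cut. C3 of 11 is a methylene between the lactone and ketone carbonyls and is the only position that can take two nitrogen atoms from a sulfonyl azide; C5 carries a single hydrogen.

**11 to hydroxy diester 10.** The ring bond O1–C2 is cut. In 10 only the ester remote from the carbinol can reach it through a six-membered transition state, so the two ester groups need no differentiation. The forward reaction has to close the ring without retro-aldol cleavage or dehydration of a sensitive aldol.

**10 to aldehyde 3 and dienolate 8 (through silylated adduct 9).** The bond between the carbinol carbon and the α-carbon is cut, an aldol disconnection. Diester 6, from which 8 is made, is symmetrical, so it does not matter which terminus of 8 reacts. The carbinol centre is the only one that needs absolute control and is assigned to a chiral Lewis acid. The ester groups are benzyl. An allyl ester would also be orthogonal to the acetate, but in 8 it would form an O-allyl O-silyl ketene acetal set up for a [3,3] sigmatropic shift. Benzyl esters are inert in 8, towards the sulfonyl azide and towards light, and come off by hydrogenolysis at 14.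

**8 to 6, and 6 to 4 and 5.** Dienolate 8 is the double O-silylation product of diester 6, which comes from commercial 4 by ester exchange with 5.

**3 to 2 to 1.** The aldehyde carbon of 3 becomes C5 of the target, and its chain already carries the acetate, so the chain terminus needs no protecting group. Aldehyde 3 comes from the symmetrical diol 1 by mono-acetylation to 2 and oxidation.

## Alternatives that were turned down

**Alternative 1:** The C4–C5 bond is disconnected by way of a temporary four-membered ring.
- **Forward key step:** acid chloride A2 (tert-butyl 4-chloro-2-methylidene-4-oxobutanoate) would be converted by an amine base into its ketene. A [2+2] cyclocondensation with aldehyde 3 under a silylated cinchona alkaloid and LiClO4 would give cis-β-lactone A1 (tert-butyl 2-[cis-2-(13-acetoxytridecyl)-4-oxooxetan-3-yl]prop-2-enoate). Acid would then remove the tert-butyl group, and the oxygen on C5 would lactonise onto the acrylic carboxyl while the old β-lactone carbonyl becomes the C4 acid.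
- **For:** one catalytic step makes the C4–C5 bond and both stereocentres. The cis four-membered ring maps onto the trans five-membered ring because the oxygen never leaves C5. The methylene is present from the start, and the route would be several steps shorter than the chosen one; on step economy it is clearly the stronger plan.
- **Against:** the ketene from A2 is an alkenyl ketene carrying an acrylate. Such ketenes dimerise and react as dienes, and the amine and chloride present can add to the acrylate or move the double bond into conjugation. The catalysed cyclocondensation is established for alkyl ketenes, so the key step extrapolates in reactivity and not only in substrate. The unmasking must open A1 by acyl–oxygen cleavage; attack at C5 would invert that centre.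
- **Comparison:** the chosen strategy is longer but keeps the acrylate out of the molecule until the last step and relies on reaction classes with close precedent at every stage.

**Alternative 2:** The bonds from C4 to its carboxyl carbon and from C3 to the methylene carbon are disconnected on a preformed lactone.
- **Forward key step:** (CH2=CH)2CuLi would add to C4 of butenolide A3 ((R)-13-(5-oxo-2,5-dihydrofuran-2-yl)tridecyl acetate) anti to the chain. The enolate would be trapped at C3 by dimethylmethyleneammonium iodide to give A4 (3,4-trans-4,5-trans-5-(13-acetoxytridecyl)-3-[(dimethylamino)methyl]-4-vinyldihydrofuran-2(3H)-one).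
- **For:** substrate-controlled anti addition to a 5-substituted butenolide followed by anti trapping is one of the most dependable ways to set this substitution pattern. On relative stereocontrol at C4 it is stronger than the equilibration used in the chosen route, and two C–C bonds form in one flask.
- **Against:** A3 must first be made enantio-enriched from 3 in several steps, and the key step closes no ring. The vinyl group is only a carboxyl surrogate: its oxidative cleavage must be done in the presence of an oxidisable tertiary amine or, after elimination, of the methylene lactone. Quaternisation and elimination add further steps, and the cuprate and the acetate coexist only at low temperature.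
- **Comparison:** the sequence would be longer than the chosen one. The chosen route has the C4 carboxyl at its final oxidation level from the first C–C bond and needs no oxidation late in the synthesis.

**Alternative 3:** The bonds O1–C2 and C2–C3 are disconnected; the lactone carbonyl comes from CO.
- **Forward key step:** anti homopropargylic alcohol A5 (anti-14-hydroxy-15-[(triisopropylsilyloxy)methyl]heptadec-16-yn-1-yl acetate) would be cyclocarbonylated with PdCl2, SnCl2 and PPh3 under CO to give A6 (trans-5-(13-acetoxytridecyl)-3-methylidene-4-[(triisopropylsilyloxy)methyl]dihydrofuran-2(3H)-one).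
- **For:** the α-methylene lactone forms directly in one step without a decarboxylation detour, which is a stronger point than in the chosen plan. A5 can be made from 3 by addition of a chiral allenylmetal reagent that sets both centres anti under reagent control.
- **Against:** that reagent needs its own enantioselective synthesis, and the step uses CO and a tin co-catalyst. After the key step the C4 substituent is still a protected alcohol. Desilylation (fluoride is basic and nucleophilic towards the acrylate and the acetate) and oxidation of the primary alcohol to the acid both have to be done on the finished Michael acceptor. The oxidation passes through an aldehyde whose α-hydrogen sits on C4 and is allylic, so epimerisation or double-bond migration is possible.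
- **Comparison:** the step count is similar. The chosen strategy carries the acrylate through no step at all and never changes the oxidation level of the C4 carboxyl carbon.

Key step: step 8

**Assumptions (remarks on the chemistry):**
- Compound 11 is drawn as the 2,4-dioxo tautomer although it should exist mainly as the 4-hydroxy-5,6-dihydro-2H-pyran-2-one enol.
- The centre between ketone and ester (C2 of 9 and 10, C5 of 11 and 12) is configurationally labile. It is left undefined in 9 and 10 and drawn as the trans isomer expected at equilibrium in 11 and 12.
- The (S)-ligand in step 5 is chosen by analogy with the usual facial preference of this catalyst type with unbranched aldehydes (Si face); the sense of induction has to be confirmed on 10 or 11.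

## Route

Step 1
Reactants: 1 tetradecane-1,14-diol
Product: 2 14-hydroxytetradecyl acetate
Conditions: Ac2O (0.9 equiv), pyridine, THF, 40 °C → rt
Reagents that add atoms: acetic anhydride, CC(=O)OC(C)=O
Why: Statistical mono-acylation of a symmetrical primary diol (nucleophilic acyl substitution); a slight deficit of anhydride limits diacetate formation, and unreacted 1 is separated by chromatography and recycled.

Step 2
Reactants: 2 14-hydroxytetradecyl acetate
Product: 3 14-oxotetradecyl acetate
Conditions: TEMPO (10 mol%), PhI(OAc)2 (1.1 equiv), CH2Cl2, rt
Reagents that add atoms: none
Why: Nitroxyl-catalysed oxidation of a primary alcohol with PhI(OAc)2 as terminal oxidant; it stops at the aldehyde and leaves the acetate untouched.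

Step 3
Reactants: 4 dimethyl 3-oxopentanedioate; 5 benzyl alcohol
Product: 6 dibenzyl 3-oxopentanedioate
Conditions: 5 (2.3 equiv), DMAP (10 mol%), PhMe, reflux, 4 Å MS (Soxhlet)
Reagents that add atoms: none
Why: Transesterification of a β-keto ester, which exchanges far more readily than a simple ester under DMAP catalysis; removal of methanol drives both ester groups to the benzyl ester.

Step 4
Reactants: 6 dibenzyl 3-oxopentanedioate
Product: 8 benzyl 5-(benzyloxy)-3,5-bis(trimethylsilyloxy)penta-2,4-dienoate, via mono-silyl enol ether 7 (not isolated)
Conditions: TMSOTf (2.2 equiv), Et3N (2.6 equiv), Et2O, 0 °C → rt; used crude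
Reagents that add atoms: trimethylsilyl trifluoromethanesulfonate, C[Si](C)(C)OS(=O)(=O)C(F)(F)F
Why: Soft enolisation and O-silylation: the first equivalent gives the conjugated silyl enol ether 7, whose remaining CH2 is α to an ester and vinylogously activated, so the second equivalent forms the ketene silyl acetal. The product is a 1,3-bis(silyloxy)diene of the kind used in Mukaiyama aldol additions, and with benzyl esters it has no [3,3] pathway open.

Step 5
Reactants: 3 14-oxotetradecyl acetate; 8 benzyl 5-(benzyloxy)-3,5-bis(trimethylsilyloxy)penta-2,4-dienoate
Product: 10 dibenzyl 2-[(1R)-14-acetoxy-1-hydroxytetradecyl]-3-oxopentanedioate (epimers at C2), via bis-silylated aldol adduct 9 (not isolated)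
Conditions: Ti(OiPr)4 (10 mol%), (S)-BINOL (11 mol%), 4 Å MS, THF, −78 → −20 °C; then TFA, THF–H2O, −78 → 0 °C
Reagents that add atoms: none
Why: Enantioselective Mukaiyama aldol addition catalysed by a chiral titanium binaphtholate Lewis acid; because 8 derives from a symmetrical diester, attack through either nucleophilic terminus gives the same constitution. The carbinol centre (R) is set by the catalyst, which with the (S)-ligand is expected to leave the Si face of the unbranched aldehyde open; the neighbouring α-centre forms without control and is labile, which is of no consequence.

Step 6
Reactants: 10 dibenzyl 2-[(1R)-14-acetoxy-1-hydroxytetradecyl]-3-oxopentanedioate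
Product: 11 benzyl (5R,6R)-6-(13-acetoxytridecyl)-2,4-dioxotetrahydro-2H-pyran-5-carboxylate
Conditions: PPTS (20 mol%), PhMe, 85 °C
Reagents that add atoms: none
Why: Acid-catalysed intramolecular transesterification (lactonisation of a δ-hydroxy β-keto ester): only the distal ester can close a six-membered ring, the proximal one would give a β-lactone, and the strongly enolised β-keto lactone is a thermodynamic sink. Mild acid instead of base keeps retro-aldol cleavage, and with it loss of the carbinol configuration, in check.

Step 7
Reactants: 11 benzyl (5R,6R)-6-(13-acetoxytridecyl)-2,4-dioxotetrahydro-2H-pyran-5-carboxylate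
Product: 12 benzyl (5R,6R)-6-(13-acetoxytridecyl)-3-diazo-2,4-dioxotetrahydro-2H-pyran-5-carboxylate
Conditions: 4-acetamidobenzenesulfonyl azide (1.05 equiv), Et3N (1.05 equiv), MeCN, 0 °C
Reagents that add atoms: 4-acetamidobenzenesulfonyl azide, CC(=O)Nc1ccc(cc1)S(=O)(=O)N=[N+]=[N-]
Why: Regitz diazo transfer to the doubly activated C3 methylene, whose enol is about as acidic as a carboxylic acid, so one equivalent of amine suffices. C5 has a single hydrogen and cannot take up a diazo group, and one equivalent of azide avoids deacylative transfer there. The amine equilibrates C5 through the enol, so 12 should be obtained as the 5,6-trans isomer.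

Step 8
Reactants: 12 benzyl (5R,6R)-6-(13-acetoxytridecyl)-3-diazo-2,4-dioxotetrahydro-2H-pyran-5-carboxylate
Product: 14 (3R,4S,5R)-5-(13-acetoxytridecyl)-4-[(benzyloxy)carbonyl]-2-oxotetrahydrofuran-3-carboxylic acid, via acyl ketene 13 (not isolated)
Conditions: hν (254 nm, quartz), MeCN–H2O (9:1), Ar, 10 °C
Reagents that add atoms: water, O
Why: Excitation of the 2-diazo-1,3-dicarbonyl chromophore expels N2, and because both carbonyl groups are held s-Z by the ring the 1,2-shift should be concerted with nitrogen loss: the C4–C5 bond of the pyrandione moves to C3, which creates the C3–C4 bond of the lactone and leaves the former ketone carbon outside the ring as the α-oxo ketene 13. This is the Wolff rearrangement in its ring-contracting form; the closest known cases are the photolysis of 2-diazocyclohexane-1,3-diones to cyclopentanone carboxylic acids and of 3-diazo derivatives of tetramic acids and chromane-2,4-diones to β-lactam and benzofuranone carboxylic acid derivatives. The five-membered ring is closed by a suprafacial 1,2-shift within an existing ring (six to five) and not by a cyclisation, so no ring-closure rule applies. The migrating carbon keeps its configuration, so the 5,6-trans relationship of 12 becomes the 4,5-trans relationship of the lactone. The new centre C3 arises when water adds to the ketene and the resulting enol is protonated; as a malonic-type centre it should settle trans to the C4 ester under thermodynamic control, and it is erased again in step 10. The selectivity needed is migration of carbon and not of the ring oxygen on the other carbonyl: alkyl groups shift far more readily than alkoxy oxygen in Wolff rearrangements, and the lone pairs of O1 are tied up in ester resonance. Stepwise carbene chemistry such as insertion into the O–H bond of water is disfavoured by the locked s-Z geometry and short-wavelength excitation, and the benzyl ester and acetate absorb negligibly next to the diazo chromophore. Capture of 13 by water gives the C3 carboxyl directly, the group that step 10 requires.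

Step 9
Reactants: 14 (3R,4S,5R)-5-(13-acetoxytridecyl)-4-[(benzyloxy)carbonyl]-2-oxotetrahydrofuran-3-carboxylic acid
Product: 15 (3R,4S,5R)-5-(13-acetoxytridecyl)-2-oxotetrahydrofuran-3,4-dicarboxylic acid
Conditions: H2 (1 atm), 10% Pd/C, EtOAc, rt
Reagents that add atoms: none
Why: Hydrogenolysis of a benzyl ester over palladium on carbon; nothing else in 14 is reducible, the acetate and the lactone are inert, and the step has to come before the methylene exists.

Step 10
Reactants: 15 (3R,4S,5R)-5-(13-acetoxytridecyl)-2-oxotetrahydrofuran-3,4-dicarboxylic acid
Product: 17 (2R,3S)-2-(13-acetoxytridecyl)-4-methylidene-5-oxotetrahydrofuran-3-carboxylic acid, via Mannich base 16 (not isolated)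
Conditions: 37% aq. HCHO, Et2NH, NaOAc, AcOH, rt
Reagents that add atoms: formaldehyde, C=O
Why: Decarboxylative Mannich methylenation of an α-carboxy lactone: the enol of the malonic half-acid at C3 is aminomethylated by the iminium ion from formaldehyde and diethylamine, and 16 fragments with loss of CO2 and amine, which places the double bond exocyclic by construction. The buffered medium spares the acetate and does not touch C4 or C5.

## Compound list

1 | tetradecane-1,14-diol | OCCCCCCCCCCCCCCO | starting material
2 | 14-hydroxytetradecyl acetate | CC(=O)OCCCCCCCCCCCCCCO | intermediate
3 | 14-oxotetradecyl acetate (14-acetoxytetradecanal) | CC(=O)OCCCCCCCCCCCCCC=O | intermediate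
4 | dimethyl 3-oxopentanedioate | COC(=O)CC(=O)CC(=O)OC | starting material
5 | benzyl alcohol | OCc1ccccc1 | starting material
6 | dibenzyl 3-oxopentanedioate | O=C(CC(=O)OCc1ccccc1)CC(=O)OCc1ccccc1 | intermediate
7 | dibenzyl 3-(trimethylsilyloxy)pent-2-enedioate | C[Si](C)(C)OC(=CC(=O)OCc1ccccc1)CC(=O)OCc1ccccc1 | intermediate (not isolated)
8 | benzyl 5-(benzyloxy)-3,5-bis(trimethylsilyloxy)penta-2,4-dienoate | C[Si](C)(C)OC(=CC(=O)OCc1ccccc1)C=C(OCc1ccccc1)O[Si](C)(C)C | intermediate
9 | dibenzyl 2-[(1R)-14-acetoxy-1-(trimethylsilyloxy)tetradecyl]-3-(trimethylsilyloxy)pent-3-enedioate (epimers at C2) | C[Si](C)(C)OC(=CC(=O)OCc1ccccc1)C(C(=O)OCc1ccccc1)[C@H](O[Si](C)(C)C)CCCCCCCCCCCCCOC(C)=O | intermediate (not isolated)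
10 | dibenzyl 2-[(1R)-14-acetoxy-1-hydroxytetradecyl]-3-oxopentanedioate (epimers at C2) | O=C(CC(=O)OCc1ccccc1)C(C(=O)OCc1ccccc1)[C@H](O)CCCCCCCCCCCCCOC(C)=O | intermediate
11 | benzyl (5R,6R)-6-(13-acetoxytridecyl)-2,4-dioxotetrahydro-2H-pyran-5-carboxylate (5,6-trans) | O=C1O[C@H](CCCCCCCCCCCCCOC(C)=O)[C@@H](C(=O)OCc2ccccc2)C(=O)C1 | intermediate
12 | benzyl (5R,6R)-6-(13-acetoxytridecyl)-3-diazo-2,4-dioxotetrahydro-2H-pyran-5-carboxylate (5,6-trans) | O=C1O[C@H](CCCCCCCCCCCCCOC(C)=O)[C@@H](C(=O)OCc2ccccc2)C(=O)C1=[N+]=[N-] | intermediate
13 | benzyl (2R,3S)-2-(13-acetoxytridecyl)-4-(oxomethylidene)-5-oxotetrahydrofuran-3-carboxylate | O=C=C1C(=O)O[C@H](CCCCCCCCCCCCCOC(C)=O)[C@H]1C(=O)OCc2ccccc2 | intermediate (not isolated)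
14 | (3R,4S,5R)-5-(13-acetoxytridecyl)-4-[(benzyloxy)carbonyl]-2-oxotetrahydrofuran-3-carboxylic acid (all-trans) | O=C1O[C@H](CCCCCCCCCCCCCOC(C)=O)[C@@H](C(=O)OCc2ccccc2)[C@@H]1C(=O)O | intermediate
15 | (3R,4S,5R)-5-(13-acetoxytridecyl)-2-oxotetrahydrofuran-3,4-dicarboxylic acid (all-trans) | O=C1O[C@H](CCCCCCCCCCCCCOC(C)=O)[C@@H](C(=O)O)[C@@H]1C(=O)O | intermediate
16 | (4S,5R)-5-(13-acetoxytridecyl)-3-[(diethylamino)methyl]-2-oxotetrahydrofuran-3,4-dicarboxylic acid (C3 undefined) | O=C1O[C@H](CCCCCCCCCCCCCOC(C)=O)[C@@H](C(=O)O)C1(CN(CC)CC)C(=O)O | intermediate (not isolated)
17 | (2R,3S)-2-(13-acetoxytridecyl)-4-methylidene-5-oxotetrahydrofuran-3-carboxylic acid | C=C1C(=O)O[C@H](CCCCCCCCCCCCCOC(C)=O)[C@H]1C(=O)O | target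

## Step count and least certain steps

Total step count: 10.

Longest linear sequence: 8 steps (steps 1, 2, 5, 6, 7, 8, 9, 10 from 1; the branch from 4, steps 3, 4, 5 to 10, is equally long).

**Step 8 (key step).**
- What may go wrong: the carbon that has to migrate is secondary and carries an ester, so its 1,2-shift is slower than that of a simple alkyl group. Stepwise carbene pathways (insertion into the O–H bond of water, hydrogen abstraction), photoisomerisation to the diazirine or, less probably, migration of the ring oxygen could then compete. The α-carboxy lactone may also lose CO2 during concentration or chromatography, and keto–enol exchange at C5 of 12 during irradiation would leak cis isomer into the product.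
- Fallback: it sets out from 12 and changes how the ketene is made, what captures it and what is isolated. Thermolysis of 12 (chlorobenzene, 130 °C) in the presence of benzyl alcohol 5 should give, by the ground-state Wolff shift and alcohol capture of 13, the neutral and chromatographable dibenzyl (3R,4S,5R)-5-(13-acetoxytridecyl)-2-oxotetrahydrofuran-3,4-dicarboxylate F1. Hydrogenolysis of both benzyl esters (H2, Pd/C, EtOAc) returns to the route at 15.

**Step 5.**
- What may go wrong: poor facial discrimination and sluggish addition. Dienolate 8 is less nucleophilic than the bis-silyl dienolate of a simple acetoacetate because one terminus is an acrylate, and it reacts through a substituted carbon. Uncatalysed or silyl-cation-catalysed background addition would erode enantiomeric purity, and the sense of induction rests on analogy.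
- Fallback: it sets out from 6 and 3 and replaces catalyst control by resolution. The dilithium dianion of 6 (LiN(iPr)2, 2.1 equiv, THF, −78 °C) is added to 3 and quenched cold with AcOH. This gives the racemic aldol, that is 10 together with its enantiomer dibenzyl 2-[(1S)-14-acetoxy-1-hydroxytetradecyl]-3-oxopentanedioate F2. Lactonisation as in step 6 gives 11 together with benzyl (5S,6S)-6-(13-acetoxytridecyl)-2,4-dioxotetrahydro-2H-pyran-5-carboxylate F3. Preparative chromatography of the acidic enol on a chiral stationary phase removes F3 and returns to the route at 11, at the cost of half the material.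

**Step 6.**
- What may go wrong: dehydration to the alkylidene diester, or retro-aldol cleavage and re-addition (loss of enantiomeric purity), may outrun ring closure. Ester exchange of a benzyl ester needs heat, and the aldol of a β-keto ester is inherently labile.
- Fallback: it sets out from 3 and replaces the distal ester by a masked acyl ketene that lactonises under neutral conditions.
  - Benzyl (2,2-dimethyl-4-oxo-4H-1,3-dioxin-6-yl)acetate F4 is made from commercial 2,2,6-trimethyl-4H-1,3-dioxin-4-one with LiN(SiMe3)2 (2 equiv) and benzyl chloroformate in THF at −78 °C.
  - F4 is silylated (TMSOTf, Et3N) to benzyl 2-[2,2-dimethyl-4-(trimethylsilyloxy)-6H-1,3-dioxin-6-ylidene]acetate F5.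
  - F5 is added to 3 under the conditions of step 5 to give benzyl (3R)-16-acetoxy-2-(2,2-dimethyl-4-oxo-4H-1,3-dioxin-6-yl)-3-hydroxyhexadecanoate F6.
  - Brief heating of F6 (PhMe, 105 °C) expels acetone in a retro-[4+2] reaction, and the hydroxyl captures the acyl ketene, which returns to the route at 11.

**Step 7.**
- What may go wrong: base-induced ring opening. Once C3 carries the diazo group, C5–H is the most acidic proton, and its enolate can expel the lactone oxygen from C6 (E1cB). This destroys the ring and, through re-addition, the C6 configuration. Excess azide could also attack C5 with loss of the acyl group.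
- Fallback: it sets out from 11 and builds the diazo group under acidic conditions.
  - Nitrosation at C3 (NaNO2, aq. AcOH–THF, 0 °C) gives benzyl (5R,6R)-6-(13-acetoxytridecyl)-3-(hydroxyimino)-2,4-dioxotetrahydro-2H-pyran-5-carboxylate F7.
  - Reduction (Zn, AcOH, 0 °C) gives benzyl (5R,6R)-6-(13-acetoxytridecyl)-3-amino-4-hydroxy-2-oxo-5,6-dihydro-2H-pyran-5-carboxylate F8, kept as its acetate salt.
  - Diazotisation of F8 (isoamyl nitrite, AcOH–CH2Cl2, 0 °C) returns to the route at 12.

## Further compounds

F1 | step 8 | dibenzyl (3R,4S,5R)-5-(13-acetoxytridecyl)-2-oxotetrahydrofuran-3,4-dicarboxylate | O=C1O[C@H](CCCCCCCCCCCCCOC(C)=O)[C@@H](C(=O)OCc2ccccc2)[C@@H]1C(=O)OCc3ccccc3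
F2 | step 5 | dibenzyl 2-[(1S)-14-acetoxy-1-hydroxytetradecyl]-3-oxopentanedioate | O=C(CC(=O)OCc1ccccc1)C(C(=O)OCc1ccccc1)[C@@H](O)CCCCCCCCCCCCCOC(C)=O
F3 | step 5 | benzyl (5S,6S)-6-(13-acetoxytridecyl)-2,4-dioxotetrahydro-2H-pyran-5-carboxylate | O=C1O[C@@H](CCCCCCCCCCCCCOC(C)=O)[C@H](C(=O)OCc2ccccc2)C(=O)C1
F4 | step 6 | benzyl (2,2-dimethyl-4-oxo-4H-1,3-dioxin-6-yl)acetate | CC1(C)OC(=O)C=C(CC(=O)OCc2ccccc2)O1
F5 | step 6 | benzyl 2-[2,2-dimethyl-4-(trimethylsilyloxy)-6H-1,3-dioxin-6-ylidene]acetate | CC1(C)OC(O[Si](C)(C)C)=CC(=CC(=O)OCc2ccccc2)O1
F6 | step 6 | benzyl (3R)-16-acetoxy-2-(2,2-dimethyl-4-oxo-4H-1,3-dioxin-6-yl)-3-hydroxyhexadecanoate | CC1(C)OC(=O)C=C(O1)C(C(=O)OCc2ccccc2)[C@H](O)CCCCCCCCCCCCCOC(C)=O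
F7 | step 7 | benzyl (5R,6R)-6-(13-acetoxytridecyl)-3-(hydroxyimino)-2,4-dioxotetrahydro-2H-pyran-5-carboxylate | O=C1O[C@H](CCCCCCCCCCCCCOC(C)=O)[C@@H](C(=O)OCc2ccccc2)C(=O)C1=NO
F8 | step 7 | benzyl (5R,6R)-6-(13-acetoxytridecyl)-3-amino-4-hydroxy-2-oxo-5,6-dihydro-2H-pyran-5-carboxylate | O=C1O[C@H](CCCCCCCCCCCCCOC(C)=O)[C@@H](C(=O)OCc2ccccc2)C(O)=C1N
A1 | alternative 1 | tert-butyl 2-[cis-2-(13-acetoxytridecyl)-4-oxooxetan-3-yl]prop-2-enoate | O=C1O[C@H](CCCCCCCCCCCCCOC(C)=O)[C@@H]1C(=C)C(=O)OC(C)(C)C
A2 | alternative 1 | tert-butyl 4-chloro-2-methylidene-4-oxobutanoate | C=C(CC(=O)Cl)C(=O)OC(C)(C)C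
A3 | alternative 2 | (R)-13-(5-oxo-2,5-dihydrofuran-2-yl)tridecyl acetate | O=C1O[C@H](CCCCCCCCCCCCCOC(C)=O)C=C1
A4 | alternative 2 | 3,4-trans-4,5-trans-5-(13-acetoxytridecyl)-3-[(dimethylamino)methyl]-4-vinyldihydrofuran-2(3H)-one | O=C1O[C@H](CCCCCCCCCCCCCOC(C)=O)[C@@H](C=C)[C@@H]1CN(C)C
A5 | alternative 3 | anti-14-hydroxy-15-[(triisopropylsilyloxy)methyl]heptadec-16-yn-1-yl acetate | C#C[C@H](CO[Si](C(C)C)(C(C)C)C(C)C)[C@H](O)CCCCCCCCCCCCCOC(C)=O
A6 | alternative 3 | trans-5-(13-acetoxytridecyl)-3-methylidene-4-[(triisopropylsilyloxy)methyl]dihydrofuran-2(3H)-one | C=C1C(=O)O[C@H](CCCCCCCCCCCCCOC(C)=O)[C@H]1CO[Si](C(C)C)(C(C)C)C(C)C
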